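**Retrosynthetic overview**
- The last C–C bond cut is CMe2–CH(CMe2OH). It forms by a reductive hydrogen-atom-transfer (MHAT) radical 5-exo closure of an exo-isopropenyl group onto the bridgehead prenyl group. The tertiary OH comes from O2 in the same flask.
- The two-carbon bridge of the bicyclo[3.2.1]octanetrione is cut to a flat acylphloroglucinol plus isoprene monoxide. Two Pd allylations set both bridgeheads and the bridge CH.
- The arene is cut to prenyl bromide, (R)-2-methylbutanoic acid and a benzene ring made by [3+3] from 2-methoxypropene and methylmalonyl dichloride.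
- Ring order: six-membered ring, then bridging cyclopentanone, then cyclopentane.

**Assumption:** (R)-2-methylbutanoic acid, methylmalonyl dichloride and racemic isoprene monoxide are bought, and the sense of induction of the Trost ligand is checked on the first run (both antipodes are sold).

**Locants:** 12 is numbered as bicyclo[3.2.1]octane: C1 prenyl bridgehead, C5 methyl bridgehead, C7 isopropenyl carbon, C8 bridge C=O. Compounds 13–15 are numbered as tricyclo[5.3.1.0(1,5)]undecane: C1 is the bridgehead that carried the prenyl group, C3 the new CH, C4 CMe2, C5 the ring-fusion CH, C7 the methyl bridgehead, C11 the bridge C=O.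

**Step 1**
Reactants: 1 2-methoxypropene; 2 methylmalonyl dichloride (2-methylpropanedioyl dichloride)
Product: 3 5-methoxy-2-methylbenzene-1,3-diol
Conditions: CH2Cl2, −30 °C → rt, N2 sweep
Reagents that add atoms: none
Why: Effenberger-type [3+3] cycloacylation, in which the enol ether is C-acylated by one COCl, the O-methyl group blocks the usual pyrone (O-acylation) exit so that the γ-CH3 of the β-methoxyenone closes onto the second COCl, and tautomerisation to the arene drives the reaction; no stereocentre forms.

**Step 2**
Reactants: 3 5-methoxy-2-methylbenzene-1,3-diol; 4 (R)-2-methylbutanoic acid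
Product: 7 (2R)-2-methyl-1-(2,4,6-trihydroxy-3-methylphenyl)butan-1-one, via (R)-2-methylbutanoyl chloride 5 (not isolated), via aryl ketone methyl ether 6 (not isolated)
Conditions: 4, (COCl)2, cat. DMF, CH2Cl2, 0 °C; add to 3, AlCl3 (4 equiv), CH2Cl2, 0 °C → rt; then NaI, MeCN, rt; aq HCl
Reagents that add atoms: none
Why: Friedel–Crafts acylation at one of the two equivalent free positions of a very electron-rich arene, then cleavage of the AlCl3-activated aryl methyl ether by iodide in the same flask; the (R) centre comes unchanged from 4 and working at or below rt avoids enolisation.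

**Step 3**
Reactants: 7 (2R)-2-methyl-1-(2,4,6-trihydroxy-3-methylphenyl)butan-1-one; 8 prenyl bromide (1-bromo-3-methylbut-2-ene)
Product: 9 (2R)-2-methyl-1-[2,4,6-trihydroxy-3-methyl-5-(3-methylbut-2-en-1-yl)phenyl]butan-1-one
Conditions: 8 (1.0 equiv), aq KOH, 0 °C
Reagents that add atoms: none
Why: Aqueous-base C-alkylation of an acylphloroglucinol (solvated phenoxide oxygens, soft allylic bromide) goes to the only unsubstituted ring carbon and the product re-aromatises; one equivalent of 8 at 0 °C limits over-alkylation and no new stereocentre arises.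

**Step 4**
Reactants: 9 (2R)-2-methyl-1-[2,4,6-trihydroxy-3-methyl-5-(3-methylbut-2-en-1-yl)phenyl]butan-1-one; 10 isoprene monoxide (2-methyl-2-vinyloxirane, racemic)
Product: 12 (1S,5S,7S)-4-hydroxy-5-methyl-3-[(2R)-2-methylbutanoyl]-1-(3-methylbut-2-en-1-yl)-7-(prop-1-en-2-yl)bicyclo[3.2.1]oct-3-ene-2,8-dione (isopropenyl exo = syn to C8=O), via dearomatised allylic alcohol 11 (not isolated)
Conditions: Pd2(dba)3·CHCl3 (2.5 mol %), DACH-phenyl Trost ligand (7.5 mol %, as the single enantiomer that gives (6S)-11), CH2Cl2, 0 °C; then 45 °C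
Reagents that add atoms: none
Why: Proposed new method: a double Tsuji–Trost allylation used as a dearomative (3+2) annulation, in which Pd(0) opens the vinyl epoxide, the alkoxide deprotonates 9 and the less hindered methyl-bearing ring carbon attacks the distal CH2 terminus inside the chiral pocket (sets C5 as S; closest known types are neutral 1,4-alkylation with vinyl epoxides and Pd/Trost-ligand allylic dearomatisation of 1-methyl-2-naphthols; attack at the prenyl-bearing carbon is the expected minor pathway, estimated at about 1:2–3, and leads to a separable isomeric bicycle), after which the vinylogous acid 11 (pKa about 5) activates its own allylic OH for a second ionisation and the prenyl-bearing enol carbon closes 5-exo on the internal allyl terminus (as in Tsuji 3-vinylcyclopentanone closures and Pd conjunctive annulations of acylphloroglucinols), which fixes C1 (S) through the bridge and places the isopropenyl group exo at C7 (S), away from the enolate bridge, while O-allylation stays reversible under Pd(0).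

**Step 5**
Reactants: 12 the bicyclic trione of step 4
Product: 15 (1S,3S,5S,7S)-8-hydroxy-3-(2-hydroxypropan-2-yl)-4,4,7-trimethyl-9-[(2R)-2-methylbutanoyl]tricyclo[5.3.1.0(1,5)]undec-8-ene-10,11-dione, via isopropenyl tricycle 13 (not isolated), via tertiary hydroperoxide 14 (not isolated)
Conditions: Co(salen-tBu4)Cl (10 mol %), PhSiH3 (0.2 equiv), 2,6-lutidine (1 equiv), PhH, rt, Ar; then Mn(dpm)3 (10 mol %), PhSiH3 (2 equiv), i-PrOH, O2 (1 atm), 0 °C; then PPh3
Reagents that add atoms: dioxygen O=O
Why: MHAT radical cycloisomerisation followed by Mukaiyama hydration, in which Co–H gives H• to the 1,1-disubstituted alkene faster than to the trisubstituted one, the tertiary radical held exo beside the bridgehead prenyl group closes 5-exo to the only possible cis-fused ring (no O2 is present yet, so it is not intercepted) and returns H• to Co(II) to leave 13, whose new isopropenyl group is then hydrated through the tertiary radical with O2 and the hydroperoxide is reduced by PPh3; C1, C5 and C7 are carried over from 12, whereas the new centre C3 is set in the closure under weak control only (a boat-like transition state gives 13, a chair-like one its epimer, about 1:1 estimated), so 15 is separated from its C3 epimer by chromatography, which its OH···O=C11 hydrogen bond should help.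

**Compound list**
1 | 2-methoxypropene | COC(C)=C | starting material
2 | methylmalonyl dichloride | CC(C(=O)Cl)C(=O)Cl | starting material
3 | 5-methoxy-2-methylbenzene-1,3-diol | COc1cc(O)c(C)c(O)c1 | intermediate
4 | (R)-2-methylbutanoic acid | CC[C@@H](C)C(=O)O | starting material
5 | (R)-2-methylbutanoyl chloride | CC[C@@H](C)C(=O)Cl | intermediate
6 | (2R)-1-(2,4-dihydroxy-6-methoxy-3-methylphenyl)-2-methylbutan-1-one | CC[C@@H](C)C(=O)c1c(O)c(C)c(O)cc1OC | intermediate
7 | (2R)-2-methyl-1-(2,4,6-trihydroxy-3-methylphenyl)butan-1-one | CC[C@@H](C)C(=O)c1c(O)c(C)c(O)cc1O | intermediate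
8 | prenyl bromide | CC(C)=CCBr | starting material
9 | (2R)-2-methyl-1-[2,4,6-trihydroxy-3-methyl-5-(3-methylbut-2-en-1-yl)phenyl]butan-1-one | CC[C@@H](C)C(=O)c1c(O)c(C)c(O)c(CC=C(C)C)c1O | intermediate
10 | isoprene monoxide (racemic) | CC1(C=C)CO1 | starting material
11 | (6S)-3,5-dihydroxy-6-[(2E)-4-hydroxy-3-methylbut-2-en-1-yl]-6-methyl-4-[(2R)-2-methylbutanoyl]-2-(3-methylbut-2-en-1-yl)cyclohexa-2,4-dien-1-one | CC[C@@H](C)C(=O)C1=C(O)[C@](C)(C/C=C(\C)CO)C(=O)C(CC=C(C)C)=C1O | intermediate
12 | (1S,5S,7S)-4-hydroxy-5-methyl-3-[(2R)-2-methylbutanoyl]-1-(3-methylbut-2-en-1-yl)-7-(prop-1-en-2-yl)bicyclo[3.2.1]oct-3-ene-2,8-dione | CC[C@@H](C)C(=O)C1=C(O)[C@]2(C)C[C@@H](C(C)=C)[C@](CC=C(C)C)(C1=O)C2=O | intermediate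
13 | (1S,3R,5S,7S)-8-hydroxy-4,4,7-trimethyl-9-[(2R)-2-methylbutanoyl]-3-(prop-1-en-2-yl)tricyclo[5.3.1.0(1,5)]undec-8-ene-10,11-dione | CC[C@@H](C)C(=O)C1=C(O)[C@]2(C)C[C@H]3C(C)(C)[C@@H](C(C)=C)C[C@@]3(C1=O)C2=O | intermediate
14 | (1S,3S,5S,7S)-3-(2-hydroperoxypropan-2-yl) analogue of 15 | CC[C@@H](C)C(=O)C1=C(O)[C@]2(C)C[C@H]3C(C)(C)[C@@H](C(C)(C)OO)C[C@@]3(C1=O)C2=O | intermediate
15 | (1S,3S,5S,7S)-8-hydroxy-3-(2-hydroxypropan-2-yl)-4,4,7-trimethyl-9-[(2R)-2-methylbutanoyl]tricyclo[5.3.1.0(1,5)]undec-8-ene-10,11-dione | CC[C@@H](C)C(=O)C1=C(O)[C@]2(C)C[C@H]3C(C)(C)[C@@H](C(C)(C)O)C[C@@]3(C1=O)C2=O | target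

**Total step count:** 5. **Longest linear sequence:** 5 (1/2 → 3 → 7 → 9 → 12 → 15).

**Steps most likely to fail**

**Step 5.** The risks are weak control at C3, quenching of Co–H by the acidic substrate, and drift of the exo-isopropenyl group to an isopropylidene.
- The fallback sets out from 13 and returns at 15. It replaces face selection in the C–C closure by delivery of a hydrogen atom to a ring radical.
- The flask is worked up after the argon stage. 13 is taken together with its C3 epimer, the (3S)-isopropenyl tricycle F6.
- Acid isomerisation (TsOH, benzene) erases the centre in both and gives the tetrasubstituted isopropylidene tricycle F7.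
- Epoxidation from the open convex face (DMDO) gives the spiro-epoxide F8.
- F8 is opened reductively with Cp2TiCl2/Mn/H2O. Homolysis of the ring C–O bond gives the tertiary C3 radical. This radical takes H from the convex face, which pushes CMe2OH to the side of the C11 carbonyl and gives 15.

**Step 4.** The risks are attack by the prenyl-bearing instead of the methyl-bearing carbon, a slow second ionisation, and modest enantioselectivity.
- The fallback sets out from 9 and returns at 13.
- 9 is C-prenylated with 8 at the methyl-bearing carbon under a cinchona-derived phase-transfer catalyst (CsOH·H2O, toluene, −40 °C). This gives the (6S)-diprenyl dienone F5.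
- Mn(OAc)3/Cu(OAc)2 in AcOH then closes both five-membered rings from the ring-centred tricarbonyl radical. Cu(II) oxidation ends the sequence at the isopropenyl group, giving 13 plus its C3 epimer.
- This material enters the O2 stage of step 5.

**Step 1.** The risks are pyrone or oligomer formation and loss of the enol ether to HCl.
- The fallback sets out from 2 and returns at 7. It makes use of the pyrone exit instead of fighting it.
- 2 and isopropenyloxytrimethylsilane give 4-hydroxy-3,6-dimethyl-2H-pyran-2-one F1.
- Me2SO4/K2CO3 gives 4-methoxy-3,6-dimethyl-2H-pyran-2-one F2.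
- NaOMe/MeOH at 180 °C gives 5-methoxy-4-methylbenzene-1,3-diol F3. Here the vinylogous enolate of the 6-methyl group attacks the lactone carbonyl in an intramolecular Claisen ring transformation.
- Acylation with 5 (AlCl3) between the two hydroxyls gives (2R)-1-(2,6-dihydroxy-4-methoxy-3-methylphenyl)-2-methylbutan-1-one F4.
- BBr3 then gives 7.

**Further compounds**
F1 | step 1 | 4-hydroxy-3,6-dimethyl-2H-pyran-2-one | CC1=CC(O)=C(C)C(=O)O1
F2 | step 1 | 4-methoxy-3,6-dimethyl-2H-pyran-2-one | CC1=CC(OC)=C(C)C(=O)O1
F3 | step 1 | 5-methoxy-4-methylbenzene-1,3-diol | COc1cc(O)cc(O)c1C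
F4 | step 1 | (2R)-1-(2,6-dihydroxy-4-methoxy-3-methylphenyl)-2-methylbutan-1-one | CC[C@@H](C)C(=O)c1c(O)c(C)c(OC)cc1O
F5 | step 4 | (6S)-3,5-dihydroxy-6-methyl-4-[(2R)-2-methylbutanoyl]-2,6-bis(3-methylbut-2-en-1-yl)cyclohexa-2,4-dien-1-one | CC[C@@H](C)C(=O)C1=C(O)[C@](C)(CC=C(C)C)C(=O)C(CC=C(C)C)=C1O
F6 | step 5 | (1S,3S,5S,7S)-isopropenyl tricycle (C3 epimer of 13) | CC[C@@H](C)C(=O)C1=C(O)[C@]2(C)C[C@H]3C(C)(C)[C@H](C(C)=C)C[C@@]3(C1=O)C2=O
F7 | step 5 | (1S,5S,7S)-3-(propan-2-ylidene) tricycle | CC[C@@H](C)C(=O)C1=C(O)[C@]2(C)C[C@H]3C(C)(C)C(=C(C)C)C[C@@]3(C1=O)C2=O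
F8 | step 5 | spiro-epoxide of F7 with the oxygen on the convex face | CC[C@@H](C)C(=O)C1=C(O)[C@]2(C)C[C@H]3C(C)(C)[C@]4(OC4(C)C)C[C@@]3(C1=O)C2=O
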